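The six-membered ring (C1–C2–C3–C4–C5–C8) is cut away from the cyclopentanone ring C1–C7–C6–C5–C8. In that ring the ketone C8 has both β-carbons, C7 and C6, arylated and trans. This is the pattern left by a conrotatory 4π closure of a 1,5-diaryl divinyl ketone. The key step is a chiral-Lewis-acid Nazarov cyclisation ended by hydride transfer. In one operation it forms C6–C7, closes the five-membered ring and sets both stereocentres, while C6 stays sp3. Its precursor is an (E,E)-2-acetyl-1,5-diarylpentadienone with silyl-protected phenols. The acetyl group supplies C2 and C3 for the later bridging through C4.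

Key step: step 6

**Numbering** (bicyclo[3.2.1]octane core, used for every intermediate): C1 and C5 are bridgeheads and C2 is the enone carbonyl. C3=C4 carries the styryl arm on C4. C6 bears the exo 3,5-dioxygenated aryl, C7 the endo 4-oxygenated aryl, and C8 is the bridging carbonyl.

**Design remarks**
- **Phenol protection.** The phenols travel as TIPS ethers. In the target the C1–C7 bond is aligned with both carbonyl π systems and carries a 4-oxygenated aryl group. Strong Lewis or Brønsted acid, or free phenoxide, could therefore break it, with rearomatisation of the six-membered ring. The last step must be near neutral.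
- **Blocking C1.** An enolised C1 is planar and cannot become a bridgehead, and it also offers the oxygen on C8 as the ring-closing nucleophile. That would give a dihydropyranone at the enone level, or a γ-pyranone at the triketone level. C1 is therefore made quaternary for three steps and the bridge is closed by carbon attack from C5.
- **Bases to avoid.** Alkoxide and hydroxide are kept away from the bridged, non-enolisable 1,3-diketones, which would open by retro-Claisen cleavage.

**Assumption:** the ligand antipode that gives the drawn sense of conrotation cannot be derived from precedent. Whichever one delivers the drawn enantiomer is taken, as judged from a first run.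

Step 1
Reactants: 1 3,5-dihydroxybenzaldehyde
Product: 2 3,5-bis(triisopropylsilyloxy)benzaldehyde
Conditions: TIPSCl (2.3 equiv), imidazole, DMF, rt
Reagents that add atoms: chlorotriisopropylsilane, CC(C)[Si](Cl)(C(C)C)C(C)C
Why: Imidazole-mediated O-silylation of both phenols should give TIPS aryl ethers that tolerate the amines, dilute acid, Lewis acids and radicals used later and leave under buffered fluoride.

Step 2
Reactants: 3 4-hydroxybenzaldehyde
Product: 4 4-(triisopropylsilyloxy)benzaldehyde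
Conditions: TIPSCl (1.2 equiv), imidazole, DMF, rt
Reagents that add atoms: chlorotriisopropylsilane, CC(C)[Si](Cl)(C(C)C)C(C)C
Why: This is the same O-silylation as step 1, and one aldehyde then serves both the C7 aryl group and the styryl arm.

Step 3
Reactants: 4 4-(triisopropylsilyloxy)benzaldehyde
Product: 5 (E)-3-[4-(triisopropylsilyloxy)phenyl]prop-2-enal
Conditions: Ph3P=CHCHO (1.05 equiv), toluene, 80 °C
Reagents that add atoms: (triphenylphosphoranylidene)acetaldehyde, O=CC=P(c1ccccc1)(c1ccccc1)c1ccccc1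
Why: Wittig olefination with the stabilised formyl ylide should give the E-enal, and the near-stoichiometric ylide limits a second homologation.

Step 4
Reactants: 6 pentane-2,4-dione (3 equiv); 2 3,5-bis(triisopropylsilyloxy)benzaldehyde
Product: 9 (E)-6-[3,5-bis(triisopropylsilyloxy)phenyl]hex-5-ene-2,4-dione, via dibutoxyboron acetylacetonate 7 (not isolated), via dibutoxyboron chelate of the enedione 8 (not isolated)
Conditions: B(OBu)3 (as template and water scavenger), n-BuNH2 (cat.), EtOAc, 70 °C; then aq. citric acid, rt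
Reagents that add atoms: none
Why: In this boron-templated aldol condensation the chelate 7 masks the central carbon and acidifies the methyl groups, so one methyl condenses with 2 to the E-enone while the excess of 6 holds back the double condensation.

Step 5
Reactants: 9 (E)-6-[3,5-bis(triisopropylsilyloxy)phenyl]hex-5-ene-2,4-dione; 4 4-(triisopropylsilyloxy)benzaldehyde
Product: 10 (1E,4E)-4-acetyl-1-[3,5-bis(triisopropylsilyloxy)phenyl]-5-[4-(triisopropylsilyloxy)phenyl]penta-1,4-dien-3-one
Conditions: piperidine (cat.), AcOH (cat.), toluene, Dean–Stark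
Reagents that add atoms: none
Why: Knoevenagel condensation occurs at the only doubly activated CH2, and the drawn isomer (aryl cis to the small acetyl group, trans to C8) should be the less crowded one.

Step 6
Reactants: 10 (1E,4E)-4-acetyl-1-[3,5-bis(triisopropylsilyloxy)phenyl]-5-[4-(triisopropylsilyloxy)phenyl]penta-1,4-dien-3-one
Product: 13 1-{(4R,5R)-4-[3,5-bis(triisopropylsilyloxy)phenyl]-2-hydroxy-5-[4-(triisopropylsilyloxy)phenyl]cyclopent-1-en-1-yl}ethan-1-one (ring enol of the 3,4-trans 2-acetylcyclopentanone), via copper-bound oxyallyl zwitterion 11 (not isolated), via triethylsilyl enol ether 12 (not isolated)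
Conditions: Cu(SbF6)2 (20 mol %), t-Bu-box (22 mol %, used as whichever enantiomer delivers (4R,5R)-13), Et3SiH (3 equiv, slow addition), 4 Å MS, CH2Cl2, −20 °C to rt; then aq. citric acid
Reagents that add atoms: none
Why: Proposed new method: the 1,3-diketone unit of 10 (the oxygens on C8 and C2) chelates the chiral copper Lewis acid, and the resulting U-shaped pentadienyl cation closes ring C1–C7–C6–C5–C8 by a thermal conrotatory 4π electrocyclisation that forms C6–C7 and gives oxyallyl species 11. The closest known reaction types are the Lewis-acid Nazarov cyclisation of 2-acyl and 2-alkoxycarbonyl divinyl ketones, its enantioselective copper bis(oxazoline) version and the silane-interrupted (reductive) Nazarov reaction, which have not yet been run together on a 1,5-diaryl substrate. Both aryl groups lie outside in the cation, so conrotation fixes the C6/C7 trans relation by orbital symmetry, while the ligand chooses the sense of rotation and with it the absolute configuration of C7 and C6 at once. In 11 the negative end rests on C1 as a copper 1,3-diketonate, so the positive end is C5, hydride from Et3SiH adds there, and silyl transfer to oxygen (12) releases the catalyst before aqueous work-up gives 13. The step needs hydride capture to outrun loss of the C6 proton (excess silane, low temperature), cyclisation to outrun ionic reduction of the arylidene diketone (slow silane addition), and no arene trapping of 11, which the TIPS groups flanking every activated position of the resorcinol ring should secure. Any Z isomer at the arylidene bond equilibrates on the Lewis acid, and only the E form can fold into the U shape.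

Step 7
Reactants: 13 ring enol of the trans 2-acetyl-3,4-diarylcyclopentanone; 5 (E)-3-[4-(triisopropylsilyloxy)phenyl]prop-2-enal
Product: 16 (2E,4E)-1-{(4R,5R)-4-[3,5-bis(triisopropylsilyloxy)phenyl]-2-hydroxy-5-[4-(triisopropylsilyloxy)phenyl]cyclopent-1-en-1-yl}-5-[4-(triisopropylsilyloxy)phenyl]penta-2,4-dien-1-one, via dibutoxyboron chelate of the acetyl ketone 14 (not isolated), via dibutoxyboron chelate of the dienone 15 (not isolated)
Conditions: B(OBu)3, n-BuNH2 (cat.), EtOAc, 60 °C; then aq. citric acid, rt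
Reagents that add atoms: none
Why: This second boron-templated aldol condensation forms C3=C4 at the unhindered acetyl methyl group, because C1 is masked in chelate 14 and C5 is shielded by the neighbouring C6 aryl group, and no stereocentre is touched.

Step 8
Reactants: 16 enolised dienoyl cyclopentanone
Product: 17 (2R,3R,4R)-2-chloro-4-[3,5-bis(triisopropylsilyloxy)phenyl]-3-[4-(triisopropylsilyloxy)phenyl]-2-{(2E,4E)-5-[4-(triisopropylsilyloxy)phenyl]penta-2,4-dienoyl}cyclopentan-1-one (Cl trans and dienoyl chain cis to the C7 aryl group)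
Conditions: NCS (1.05 equiv), CH2Cl2, 0 °C
Reagents that add atoms: N-chlorosuccinimide, O=C1CCC(=O)N1Cl
Why: In this electrophilic α-chlorination of an enolised 1,3-diketone, chlorine should enter C1 anti to the adjacent C7 aryl group, which places the chain on the face needed for bridging, makes C1 sp3 and non-enolisable, and leaves C5 as the only enolisable carbon.

Step 9
Reactants: 17 C1-chloro dienoyl cyclopentanone
Product: 19 1-chloro-2-(tert-butyldimethylsilyloxy)-6-exo-[3,5-bis(triisopropylsilyloxy)phenyl]-7-endo-[4-(triisopropylsilyloxy)phenyl]-4-{(E)-2-[4-(triisopropylsilyloxy)phenyl]ethenyl}bicyclo[3.2.1]oct-2-en-8-one (C4–H syn to C8 and styryl equatorial), via C5 silyl enol ether 18 (not isolated)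
Conditions: TBSOTf (1.5 equiv), Et3N (2 equiv), CH2Cl2 (0.01 M), −78 to 0 °C
Reagents that add atoms: tert-butyldimethylsilyl triflate, CC(C)(C)[Si](C)(C)OS(=O)(=O)C(F)(F)F
Why: In this silyl triflate/amine-promoted intramolecular Mukaiyama–Michael addition (6-(enolendo)-endo-trig), C5 of 18 can reach C4 only on the face that carries the chain, anti to the C6 aryl group, which sets C5 (C6 aryl exo, C7 aryl endo), the E-enone puts the styryl group equatorial at the transient centre C4, and trapping of the C2 enolate as its silyl ether should make the closure irreversible.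

Step 10
Reactants: 19 bridgehead chloride
Product: 20 2-(tert-butyldimethylsilyloxy)-6-exo-[3,5-bis(triisopropylsilyloxy)phenyl]-7-endo-[4-(triisopropylsilyloxy)phenyl]-4-{(E)-2-[4-(triisopropylsilyloxy)phenyl]ethenyl}bicyclo[3.2.1]oct-2-en-8-one
Conditions: Bu3SnH (1.5 equiv), AIBN (portions), toluene, 100 °C
Reagents that add atoms: none
Why: In this tin hydride radical-chain dehalogenation the bridgehead radical at C1 cannot invert or eliminate, so hydrogen should take the place of chlorine with the C1 geometry fixed by the cage, and stannyl addition to the styryl group is reversible.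

Step 11
Reactants: 20 bicyclic silyl enol ether
Product: 21 (1R,5S,6S,7S)-6-[3,5-bis(triisopropylsilyloxy)phenyl]-7-[4-(triisopropylsilyloxy)phenyl]-4-{(E)-2-[4-(triisopropylsilyloxy)phenyl]ethenyl}bicyclo[3.2.1]oct-3-ene-2,8-dione
Conditions: Pd(OAc)2 (1.1 equiv), MeCN/DMSO, rt to 40 °C
Reagents that add atoms: none
Why: In this Saegusa–Ito oxidation palladium can sit only on C3 because C1 is a bridgehead, it should bind on the open face syn to C8 where the axial C4–H lies, and syn β-hydride elimination then gives the C3=C4 dienone and removes the transient centre C4.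

Step 12
Reactants: 21 tetra-TIPS ether of the target
Product: 22 (1R,5S,6S,7S)-6-(3,5-dihydroxyphenyl)-7-(4-hydroxyphenyl)-4-[(E)-2-(4-hydroxyphenyl)ethenyl]bicyclo[3.2.1]oct-3-ene-2,8-dione
Conditions: TBAF/AcOH (1:1, 5 equiv), THF, 0 °C
Reagents that add atoms: none
Why: Fluoride desilylation of aryl silyl ethers, buffered with acetic acid, should free the four phenols without phenoxide or strong acid, so the C1–C7 bond, the non-enolisable 1,3-diketone and all four stereocentres stay untouched.

**Compound list**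
1 | 3,5-dihydroxybenzaldehyde | O=Cc1cc(O)cc(O)c1 | starting material
2 | 3,5-bis(triisopropylsilyloxy)benzaldehyde | O=Cc1cc(O[Si](C(C)C)(C(C)C)C(C)C)cc(O[Si](C(C)C)(C(C)C)C(C)C)c1 | intermediate
3 | 4-hydroxybenzaldehyde | O=Cc1ccc(O)cc1 | starting material
4 | 4-(triisopropylsilyloxy)benzaldehyde | O=Cc1ccc(O[Si](C(C)C)(C(C)C)C(C)C)cc1 | intermediate
5 | (E)-3-[4-(triisopropylsilyloxy)phenyl]prop-2-enal | O=C/C=C/c1ccc(O[Si](C(C)C)(C(C)C)C(C)C)cc1 | intermediate
6 | pentane-2,4-dione | CC(=O)CC(C)=O | starting material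
7 | dibutoxyboron acetylacetonate (not isolated) | CC1=CC(C)=[O+][B-](OCCCC)(OCCCC)O1 | intermediate
8 | dibutoxyboron chelate of 9 (not isolated) | CC1=CC(/C=C/c2cc(O[Si](C(C)C)(C(C)C)C(C)C)cc(O[Si](C(C)C)(C(C)C)C(C)C)c2)=[O+][B-](OCCCC)(OCCCC)O1 | intermediate
9 | (E)-6-[3,5-bis(triisopropylsilyloxy)phenyl]hex-5-ene-2,4-dione | CC(=O)CC(=O)/C=C/c1cc(O[Si](C(C)C)(C(C)C)C(C)C)cc(O[Si](C(C)C)(C(C)C)C(C)C)c1 | intermediate
10 | (1E,4E)-4-acetyl-1-[3,5-bis(triisopropylsilyloxy)phenyl]-5-[4-(triisopropylsilyloxy)phenyl]penta-1,4-dien-3-one | CC(=O)/C(C(=O)/C=C/c1cc(O[Si](C(C)C)(C(C)C)C(C)C)cc(O[Si](C(C)C)(C(C)C)C(C)C)c1)=C\c1ccc(O[Si](C(C)C)(C(C)C)C(C)C)cc1 | intermediate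
11 | oxyallyl zwitterion, drawn without copper (not isolated) | CC(=O)C1=C([O-])[CH+][C@@H](c2cc(O[Si](C(C)C)(C(C)C)C(C)C)cc(O[Si](C(C)C)(C(C)C)C(C)C)c2)[C@@H]1c1ccc(O[Si](C(C)C)(C(C)C)C(C)C)cc1 | intermediate
12 | triethylsilyl enol ether of 13 (not isolated) | CC(=O)C1=C(O[Si](CC)(CC)CC)C[C@@H](c2cc(O[Si](C(C)C)(C(C)C)C(C)C)cc(O[Si](C(C)C)(C(C)C)C(C)C)c2)[C@@H]1c1ccc(O[Si](C(C)C)(C(C)C)C(C)C)cc1 | intermediate
13 | (3,4-trans)-2-acetyl-4-[3,5-bis(triisopropylsilyloxy)phenyl]-3-[4-(triisopropylsilyloxy)phenyl]cyclopentan-1-one, drawn as ring enol, (4R,5R) in the enol numbering | CC(=O)C1=C(O)C[C@@H](c2cc(O[Si](C(C)C)(C(C)C)C(C)C)cc(O[Si](C(C)C)(C(C)C)C(C)C)c2)[C@@H]1c1ccc(O[Si](C(C)C)(C(C)C)C(C)C)cc1 | intermediate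
14 | dibutoxyboron chelate of 13 (not isolated) | CC(=[O+]1)C2=C(O[B-]1(OCCCC)OCCCC)C[C@@H](c3cc(O[Si](C(C)C)(C(C)C)C(C)C)cc(O[Si](C(C)C)(C(C)C)C(C)C)c3)[C@@H]2c1ccc(O[Si](C(C)C)(C(C)C)C(C)C)cc1 | intermediate
15 | dibutoxyboron chelate of 16 (not isolated) | C(=[O+]1)(/C=C/C=C/c3ccc(O[Si](C(C)C)(C(C)C)C(C)C)cc3)C2=C(O[B-]1(OCCCC)OCCCC)C[C@@H](c3cc(O[Si](C(C)C)(C(C)C)C(C)C)cc(O[Si](C(C)C)(C(C)C)C(C)C)c3)[C@@H]2c1ccc(O[Si](C(C)C)(C(C)C)C(C)C)cc1 | intermediate
16 | enolised 2-[(2E,4E)-5-arylpenta-2,4-dienoyl]-3,4-trans-diarylcyclopentanone | O=C(/C=C/C=C/c1ccc(O[Si](C(C)C)(C(C)C)C(C)C)cc1)C1=C(O)C[C@@H](c2cc(O[Si](C(C)C)(C(C)C)C(C)C)cc(O[Si](C(C)C)(C(C)C)C(C)C)c2)[C@@H]1c1ccc(O[Si](C(C)C)(C(C)C)C(C)C)cc1 | intermediate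
17 | (2R,3R,4R)-2-chloro-2-dienoyl-3,4-diarylcyclopentanone | O=C(/C=C/C=C/c1ccc(O[Si](C(C)C)(C(C)C)C(C)C)cc1)[C@]1(Cl)C(=O)C[C@@H](c2cc(O[Si](C(C)C)(C(C)C)C(C)C)cc(O[Si](C(C)C)(C(C)C)C(C)C)c2)[C@@H]1c1ccc(O[Si](C(C)C)(C(C)C)C(C)C)cc1 | intermediate
18 | C5 tert-butyldimethylsilyl enol ether of 17 (not isolated) | O=C(/C=C/C=C/c1ccc(O[Si](C(C)C)(C(C)C)C(C)C)cc1)[C@]1(Cl)C(O[Si](C)(C)C(C)(C)C)=C[C@@H](c2cc(O[Si](C(C)C)(C(C)C)C(C)C)cc(O[Si](C(C)C)(C(C)C)C(C)C)c2)[C@@H]1c1ccc(O[Si](C(C)C)(C(C)C)C(C)C)cc1 | intermediate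
19 | 1-chloro bicyclic C2 silyl enol ether (C6 aryl exo, C7 aryl endo, C4–H syn to C8) | CC(C)(C)[Si](C)(C)OC1=C[C@H](/C=C/c2ccc(O[Si](C(C)C)(C(C)C)C(C)C)cc2)[C@H]2C(=O)[C@]1(Cl)[C@@H](c1ccc(O[Si](C(C)C)(C(C)C)C(C)C)cc1)[C@@H]2c1cc(O[Si](C(C)C)(C(C)C)C(C)C)cc(O[Si](C(C)C)(C(C)C)C(C)C)c1 | intermediate
20 | dechlorinated bicyclic C2 silyl enol ether | CC(C)(C)[Si](C)(C)OC1=C[C@H](/C=C/c2ccc(O[Si](C(C)C)(C(C)C)C(C)C)cc2)[C@H]2C(=O)[C@@H]1[C@@H](c1ccc(O[Si](C(C)C)(C(C)C)C(C)C)cc1)[C@@H]2c1cc(O[Si](C(C)C)(C(C)C)C(C)C)cc(O[Si](C(C)C)(C(C)C)C(C)C)c1 | intermediate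
21 | (1R,5S,6S,7S) tetra-TIPS ether of the target | O=C1C=C(/C=C/c2ccc(O[Si](C(C)C)(C(C)C)C(C)C)cc2)[C@H]2C(=O)[C@@H]1[C@@H](c1ccc(O[Si](C(C)C)(C(C)C)C(C)C)cc1)[C@@H]2c1cc(O[Si](C(C)C)(C(C)C)C(C)C)cc(O[Si](C(C)C)(C(C)C)C(C)C)c1 | intermediate
22 | (1R,5S,6S,7S)-6-(3,5-dihydroxyphenyl)-7-(4-hydroxyphenyl)-4-[(E)-2-(4-hydroxyphenyl)ethenyl]bicyclo[3.2.1]oct-3-ene-2,8-dione | O=C1C=C(/C=C/c2ccc(O)cc2)[C@H]2C(=O)[C@@H]1[C@@H](c1ccc(O)cc1)[C@@H]2c1cc(O)cc(O)c1 | target

**Total step count:** 12.
**Longest linear sequence:** 10 steps (1 → 2 → 9 → 10 → 13 → 16 → 17 → 19 → 20 → 21 → 22).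

**Steps most likely to fail**

Step 6.
- Possible failures:
  - weak control of the sense of conrotation;
  - reduction of divalent copper by the silane, with loss of the Lewis acid;
  - proton loss from C6 before hydride arrives;
  - direct ionic reduction of the arylidene double bond.
- Fallback: it sets out from 10 and returns at 13, and it separates ring formation from asymmetric induction. The silane-interrupted Nazarov cyclisation is run under its established achiral conditions (BF3·OEt2, Et3SiH in excess, CH2Cl2, −78 °C). The trans relation still follows from conrotation. This should give 13 together with its mirror image, the enantiomeric ring enol F1. The two are separated by preparative chromatography on a chiral stationary phase, at the price of half the material.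

Step 9.
- Possible failures:
  - the reaction stalls at the silyl enol ether because of the strain of the forming bridge;
  - chlorine is transferred from C1 to the C5 nucleophile;
  - the donor–acceptor C1–C7 bond ionises under the silyl Lewis acid.
- Fallback: it sets out from 17 and returns at 21, and it moves from the Lewis-acid silyl enol ether manifold to the enolate manifold with a different oxidation tactic. Catalytic DBU in dry toluene equilibrates 17 with the saturated bridged chloro diketone F2, C5 being the only carbon that can be deprotonated. Bu3SnH/AIBN then gives the saturated bridged diketone F3. IBX in DMSO at 65 °C dehydrogenates the only enolisable position (C3–C4) to 21.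

Step 10.
- Possible failures:
  - chlorine abstraction is slow, because the bridgehead C–Cl bond is orthogonal to both neighbouring π systems;
  - the radical chain breaks down;
  - the styryl group is hydrostannated during long heating.
- Fallback: it sets out from 16 and returns at 20, and it changes the blocking group to one that is cleaved by fast homolytic substitution at the heteroatom. PhSeCl/pyridine in CH2Cl2 at −78 °C should give the C1 phenylselenide F4, with selenium anti to the C7 aryl group. TBSOTf/Et3N closes it through its C5 silyl enol ether F5 to the bridged selenide F6. Bu3SnH/AIBN in benzene at 80 °C then delivers 20.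

**Further compounds**
F1 | step 6 | enantiomer of 13, (4S,5S) ring enol | CC(=O)C1=C(O)C[C@H](c2cc(O[Si](C(C)C)(C(C)C)C(C)C)cc(O[Si](C(C)C)(C(C)C)C(C)C)c2)[C@H]1c1ccc(O[Si](C(C)C)(C(C)C)C(C)C)cc1
F2 | step 9 | 1-chloro-4-styrylbicyclo[3.2.1]octane-2,8-dione (C6 aryl exo, C7 aryl endo, styryl equatorial) | O=C1C[C@H](/C=C/c2ccc(O[Si](C(C)C)(C(C)C)C(C)C)cc2)[C@H]2C(=O)[C@]1(Cl)[C@@H](c1ccc(O[Si](C(C)C)(C(C)C)C(C)C)cc1)[C@@H]2c1cc(O[Si](C(C)C)(C(C)C)C(C)C)cc(O[Si](C(C)C)(C(C)C)C(C)C)c1
F3 | step 9 | 4-styrylbicyclo[3.2.1]octane-2,8-dione (dechlorinated F2) | O=C1C[C@H](/C=C/c2ccc(O[Si](C(C)C)(C(C)C)C(C)C)cc2)[C@H]2C(=O)[C@@H]1[C@@H](c1ccc(O[Si](C(C)C)(C(C)C)C(C)C)cc1)[C@@H]2c1cc(O[Si](C(C)C)(C(C)C)C(C)C)cc(O[Si](C(C)C)(C(C)C)C(C)C)c1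
F4 | step 10 | 2-(phenylselanyl) analogue of 17 | O=C(/C=C/C=C/c1ccc(O[Si](C(C)C)(C(C)C)C(C)C)cc1)[C@]1([Se]c2ccccc2)C(=O)C[C@@H](c2cc(O[Si](C(C)C)(C(C)C)C(C)C)cc(O[Si](C(C)C)(C(C)C)C(C)C)c2)[C@@H]1c1ccc(O[Si](C(C)C)(C(C)C)C(C)C)cc1
F5 | step 10 | C5 tert-butyldimethylsilyl enol ether of F4 | O=C(/C=C/C=C/c1ccc(O[Si](C(C)C)(C(C)C)C(C)C)cc1)[C@]1([Se]c2ccccc2)C(O[Si](C)(C)C(C)(C)C)=C[C@@H](c2cc(O[Si](C(C)C)(C(C)C)C(C)C)cc(O[Si](C(C)C)(C(C)C)C(C)C)c2)[C@@H]1c1ccc(O[Si](C(C)C)(C(C)C)C(C)C)cc1
F6 | step 10 | 1-(phenylselanyl) analogue of 19 | CC(C)(C)[Si](C)(C)OC1=C[C@H](/C=C/c2ccc(O[Si](C(C)C)(C(C)C)C(C)C)cc2)[C@H]2C(=O)[C@]1([Se]c3ccccc3)[C@@H](c1ccc(O[Si](C(C)C)(C(C)C)C(C)C)cc1)[C@@H]2c1cc(O[Si](C(C)C)(C(C)C)C(C)C)cc(O[Si](C(C)C)(C(C)C)C(C)C)c1
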